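**Retrosynthetic overview**
- The benzotropolone is opened into natural (−)-epicatechin 3-O-gallate (its catechol ring becomes the benzo ring and it supplies two stereocentres) and the non-natural (2R,3R)-2-(2,3,4-trihydroxyphenyl)chromane-3,5,7-triol (its pyrogallol ring becomes the tropolone ring, C4′ leaving as CO2). The seven-membered ring is formed last.
- The 2,3-cis flavan-3-ol comes from a racemic flavan-3-one by reductive dynamic kinetic resolution, which sets C2 and C3 together.
- The flavan-3-one comes from a 3-hydroxyflavylium salt, made by Robinson condensation of 2,4,6-trihydroxybenzaldehyde with an α-hydroxyacetophenone (C3–C4 and O1–C2).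
- Key C–C bond (C2–C3): carbene-catalysed acyl-anion addition of 2,3,4-tris(benzyloxy)benzaldehyde to formaldehyde, joining two carbonyl carbons.
- Ring order: pyrylium C-ring, then its reduction to the chiral pyran, then the tropolone ring.

Assumption: in step 4 the (R,R)-TsDPEN catalyst is taken to give the (3R) alcohol (Noyori model with the C2 side in the role of the aryl group); if the first run shows the opposite sense, the (S,S) catalyst is used and nothing else changes.
Assumption: (−)-epicatechin 3-O-gallate from green tea counts as a commercial starting material.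

**Route**

Step 1
Reactants: 1 2,3,4-trihydroxybenzaldehyde; 2 benzyl bromide
Product: 3 2,3,4-tris(benzyloxy)benzaldehyde
Conditions: BnBr (3.6 equiv), K2CO3 (4 equiv), DMF, 70 °C, N2
Reagents that add atoms: benzyl bromide (2), BrCc1ccccc1
Why: Williamson etherification of all three phenols (the chelated 2-OH needs DMF and heat) gives a base-stable aldehyde with no acidic OH for the carbene step, and the benzyl groups are removable by hydrogenolysis.

Step 2
Reactants: 3 2,3,4-tris(benzyloxy)benzaldehyde; 4 paraformaldehyde
Product: 5 2-hydroxy-1-[2,3,4-tris(benzyloxy)phenyl]ethan-1-one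
Conditions: (CH2O)n (8 equiv), 3-benzyl-5-(2-hydroxyethyl)-4-methylthiazolium chloride (15 mol %), i-Pr2NEt (0.3 equiv), THF, 60 °C, sealed tube
Reagents that add atoms: formaldehyde from paraformaldehyde (4), C=O
Why: NHC-catalysed crossed acyloin (benzoin-type) hydroxymethylation, in which the thiazolylidene turns the formyl carbon of 3 into a catalyst-bound acyl-anion equivalent that adds to formaldehyde, the smallest and most electrophilic acceptor, so that two carbonyl carbons are joined as C2–C3 of the future flavan; the ortho-benzyloxy group suppresses homo-benzoin of 3, and no stereocentre is formed.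

Step 3
Reactants: 5 2-hydroxy-1-[2,3,4-tris(benzyloxy)phenyl]ethan-1-one; 6 2,4,6-trihydroxybenzaldehyde
Product: 7 3,5,7-trihydroxy-2-[2,3,4-tris(benzyloxy)phenyl]chromenylium chloride
Conditions: HCl (g), dry EtOAc/MeOH, 0 °C then 4 °C, 24–48 h; filter the red salt
Reagents that add atoms: hydrogen chloride, Cl
Why: Robinson flavylium (anthocyanidin) synthesis, in which acid-catalysed aldol condensation of the CH2OH carbon of 5 with the aldehyde of 6 and cyclodehydration through an ortho-OH form C3–C4 and O1–C2 and precipitate the pyrylium salt; a benzyl group lost to HCl would do no harm because all are removed in step 5, and no stereocentre is formed.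

Step 4
Reactants: 7 3,5,7-trihydroxy-2-[2,3,4-tris(benzyloxy)phenyl]chromenylium chloride
Product: 9 (2R,3R)-2-[2,3,4-tris(benzyloxy)phenyl]chromane-3,5,7-triol (2,3-cis), via racemic flavan-3-one 8 (not isolated)
Conditions: Hantzsch ester (1.05 equiv), degassed DMF, 0 °C → rt, Ar; then RuCl[(R,R)-TsDPEN](p-cymene) (2 mol %), HCO2H/Et3N (5:2), 40 °C
Reagents that add atoms: none
Why: Proposed new method: hydride transfer from the dihydropyridine to the benzopyrylium (at C4 or C2, either way ending in ketone 8 after tautomerisation) gives racemic 8, whose C2–H (α to C=O, benzylic, α-oxy) epimerises quickly in HCO2H/Et3N, so Noyori–Ikariya asymmetric transfer hydrogenation runs as a dynamic kinetic resolution in which the catalyst fixes C3 as R and hydride enters anti to the 2-aryl group to give the 2,3-cis (2R,3R) alcohol; the closest known reactions are DKR transfer hydrogenation of 2-arylcycloalkanones and 1-aryl-2-tetralones to cis alcohols and the cis-selective hydride reduction of benzylated flavan-3-ones.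

Step 5
Reactants: 9 (2R,3R)-2-[2,3,4-tris(benzyloxy)phenyl]chromane-3,5,7-triol
Product: 10 (2R,3R)-2-(2,3,4-trihydroxyphenyl)chromane-3,5,7-triol (2,3-cis)
Conditions: H2 (1 atm), 20% Pd(OH)2/C, THF/MeOH, rt; filter under Ar and use at once
Reagents that add atoms: none
Why: Neutral hydrogenolysis of the three aryl benzyl ethers over Pearlman's catalyst, the standard catechin deprotection, leaves the pyran C2–O bond and both stereocentres untouched.

Step 6
Reactants: 10 (2R,3R)-2-(2,3,4-trihydroxyphenyl)chromane-3,5,7-triol; 11 (−)-epicatechin 3-O-gallate, (2R,3R)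
Product: 13 (2R,3R)-2-{3,4,6-trihydroxy-5-oxo-7-[(2R,3R)-3,5,7-trihydroxychroman-2-yl]-5H-benzo[7]annulen-1-yl}-5,7-dihydroxychroman-3-yl 3,4,5-trihydroxybenzoate (CNP0217128.1), via epicatechin gallate o-quinone 12 (not isolated)
Conditions: mushroom tyrosinase, air (O2), citrate–phosphate buffer pH 5.5/1-octanol (biphasic), 25 °C; Sephadex LH-20, then RP-HPLC
Reagents that add atoms: none
Why: Theaflavin-type oxidative benzotropolone annulation, in which the enzyme oxidises only the catechol ring of 11 to quinone 12, C5′ of 10 (ortho to 4′-OH, para to 2′-OH) adds 1,4 to C6′ of 12, and re-oxidation, carbonyl addition of the catechol C5′ to the central C3′ carbon of the pyrogallol ring and oxidative loss of C4′ as CO2 close the tropolone; with a 2,3,4-trihydroxyphenyl partner this places the flavanyl group at C7 next to the tropolone oxygens, and at pH 5.5 and 25 °C none of the four stereocentres is touched.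

**Compound list**

1 | 2,3,4-trihydroxybenzaldehyde | O=Cc1ccc(O)c(O)c1O | starting material
2 | benzyl bromide | BrCc1ccccc1 | starting material
3 | 2,3,4-tris(benzyloxy)benzaldehyde | O=Cc1ccc(OCc2ccccc2)c(OCc2ccccc2)c1OCc1ccccc1 | intermediate
4 | paraformaldehyde (formaldehyde source) | C=O | starting material
5 | 2-hydroxy-1-[2,3,4-tris(benzyloxy)phenyl]ethan-1-one | O=C(CO)c1ccc(OCc2ccccc2)c(OCc2ccccc2)c1OCc1ccccc1 | intermediate
6 | 2,4,6-trihydroxybenzaldehyde | O=Cc1c(O)cc(O)cc1O | starting material
7 | 3,5,7-trihydroxy-2-[2,3,4-tris(benzyloxy)phenyl]chromenylium chloride | Oc1cc(O)c2cc(O)c(-c3ccc(OCc4ccccc4)c(OCc4ccccc4)c3OCc3ccccc3)[o+]c2c1.[Cl-] | intermediate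
8 | racemic 5,7-dihydroxy-2-[2,3,4-tris(benzyloxy)phenyl]chroman-3-one | O=C1Cc2c(O)cc(O)cc2OC1c1ccc(OCc2ccccc2)c(OCc2ccccc2)c1OCc1ccccc1 | intermediate (not isolated)
9 | (2R,3R)-2-[2,3,4-tris(benzyloxy)phenyl]chromane-3,5,7-triol, 2,3-cis | O[C@@H]1Cc2c(O)cc(O)cc2O[C@@H]1c1ccc(OCc2ccccc2)c(OCc2ccccc2)c1OCc1ccccc1 | intermediate
10 | (2R,3R)-2-(2,3,4-trihydroxyphenyl)chromane-3,5,7-triol, 2,3-cis | O[C@@H]1Cc2c(O)cc(O)cc2O[C@@H]1c1ccc(O)c(O)c1O | intermediate
11 | (−)-epicatechin 3-O-gallate, (2R,3R) | O=C(O[C@@H]1Cc2c(O)cc(O)cc2O[C@@H]1c1ccc(O)c(O)c1)c1cc(O)c(O)c(O)c1 | starting material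
12 | epicatechin gallate o-quinone, (2R,3R)-2-(3,4-dioxocyclohexa-1,5-dien-1-yl)-5,7-dihydroxychroman-3-yl 3,4,5-trihydroxybenzoate | O=C(O[C@@H]1Cc2c(O)cc(O)cc2O[C@@H]1C1=CC(=O)C(=O)C=C1)c1cc(O)c(O)c(O)c1 | intermediate (not isolated)
13 | CNP0217128.1, (2R,3R)-2-{3,4,6-trihydroxy-5-oxo-7-[(2R,3R)-3,5,7-trihydroxychroman-2-yl]-5H-benzo[7]annulen-1-yl}-5,7-dihydroxychroman-3-yl 3,4,5-trihydroxybenzoate | O=C(O[C@@H]1Cc2c(O)cc(O)cc2O[C@@H]1c1cc(O)c(O)c2c(=O)c(O)c([C@H]3Oc4cc(O)cc(O)c4C[C@H]3O)ccc12)c1cc(O)c(O)c(O)c1 | target

**Totals**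

Total step count: 6. Longest linear sequence: 6 (1 → 3 → 5 → 7 → 9 → 10 → 13).

**Steps most likely to fail, with fallbacks**

Step 2 is the first risk: an ortho-substituted, electron-rich aldehyde is a reluctant acyl donor, and formaldehyde self-condensation competes. The fallback sets out from 3 and returns at 5. Compound 3 is condensed with propane-1,3-dithiol (cat. I2, CHCl3) to 2-[2,3,4-tris(benzyloxy)phenyl]-1,3-dithiane F1. Deprotonation with n-BuLi (THF, −30 °C) gives a stoichiometric acyl-anion equivalent, which is quenched with monomeric formaldehyde to give {2-[2,3,4-tris(benzyloxy)phenyl]-1,3-dithian-2-yl}methanol F2. MeI/CaCO3 in aqueous MeCN then unmasks the ketone 5.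

Step 4 is the second risk: the rate of C2 epimerisation, the level of ee and the sense of induction are untested on a flavan-3-one. The fallback sets out from 7 and returns at 9. The Hantzsch-ester reduction is run alone and racemic 8 is isolated. L-Selectride (THF, −78 °C, excess to allow for the two phenols) attacks anti to the 2-aryl group and gives only the 2,3-cis alcohol as the racemate, that is 9 together with its mirror image (2S,3S)-2-[2,3,4-tris(benzyloxy)phenyl]chromane-3,5,7-triol F3. The two are separated on a preparative chiral stationary phase (HPLC or SFC) and 9 is carried on.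

Step 6 is the third risk: the yield is expected to be low to moderate because of redox exchange that over-oxidises 10 and self-coupling of 11 through its galloyl group. The fallback sets out from 10 and 11 and returns at 13. Quinone 12 is generated separately (11, tyrosinase, O2, pH 5.5, 5 °C) and the enzyme is removed by ultrafiltration. Two equivalents of the cold quinone solution are added to 10 under argon, so that 12 is the only oxidant; the second equivalent re-oxidises the first adduct and is returned as 11. The reaction then stops at the benzo-fused bicyclo[3.2.1]octenedione ketol F4, which is isolated on Sephadex LH-20. Brief treatment with H2O2/NaHCO3 at 0 °C hydrates and cleaves the bridging ketone with oxidative loss of CO2 and gives 13.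

**Further compounds**

F1 | step 2 | 2-[2,3,4-tris(benzyloxy)phenyl]-1,3-dithiane | C1(SCCCS1)c1ccc(OCc2ccccc2)c(OCc2ccccc2)c1OCc1ccccc1
F2 | step 2 | {2-[2,3,4-tris(benzyloxy)phenyl]-1,3-dithian-2-yl}methanol | OCC1(SCCCS1)c1ccc(OCc2ccccc2)c(OCc2ccccc2)c1OCc1ccccc1
F3 | step 4 | (2S,3S)-2-[2,3,4-tris(benzyloxy)phenyl]chromane-3,5,7-triol, enantiomer of 9 | O[C@H]1Cc2c(O)cc(O)cc2O[C@H]1c1ccc(OCc2ccccc2)c(OCc2ccccc2)c1OCc1ccccc1
F4 | step 6 | bicyclo[3.2.1]octane adduct of 10 and 12 (bridging C4′ ketone, tertiary C3′ alcohol, C2′ enone; the two transient bridgehead configurations not assigned) | O=C(O[C@@H]1Cc2c(O)cc(O)cc2O[C@@H]1c1cc(O)c(O)c2c1C1C=C([C@H]3Oc4cc(O)cc(O)c4C[C@H]3O)C(=O)C2(O)C1=O)c1cc(O)c(O)c(O)c1
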